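Which option adds most target to the eta flask once it has stood for 40 min?

| flask | substrate | catalyst | remark | time |
|---|---|---|---|---|
| eta | 0.11 M | 0.55 mM | the very flask that is asked about, followed so far |  |
| alpha | 0.17 M | 0.55 mM | run made earlier |  |
| flask | 0.11 M | 0.55 mM |  | 40 min |

| run | time / min | target / % |
|---|---|---|
| eta | 6.00 | 21 |
| eta | 12.0 | 29 |
| eta | 20.0 | 30 |
| eta | 25.0 | 30 |
| eta | 30.0 | 29 |
| alpha | 2.50 | 15 |
| alpha | 8.00 | 25 |
| alpha | 12.0 | 27 |
| alpha | 20.0 | 30 |
| alpha | 30.0 | 30 |

(each reading ± 1.5 percentage points)

- autumn: at 40 min take out 90 % of the target then present, then wait 40 min
- midnight: at 40 min add substrate, 50.0 % of the amount charged, then wait 40 min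
- summer: change nothing and wait 40 min more
- dawn: at 40 min add catalyst, 50.0 % of the amount charged, then wait 40 min

- target that was removed still counts
- the numbers in the tables scatter with a standard deviation of 1.5 percentage points
- additions bring no volume worth counting

* target, in percent of the substrate first charged, at 40 min
* which option adds most target ("none" when 2 percentage points or less is all one gets) (autumn / midnight / summer / dawn / none)
* target present, with what was taken out counted in, in percent of the substrate first charged, after autumn
* target present, with what was taken out counted in, in percent of the substrate first charged, after summer

I start from the readings that have stopped moving. The eta flask shows 30 %, 30 % and 29 % late on, and the alpha run shows 30 % and 30 %. Their mean is 29.8 % of the charge. I carry it as the plateau share, the fraction of the material in a flask that stands as target once the flask stops moving.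

Has the eta flask arrived by 40 min? Its first reading, at 6.00 min, lies 8.8 percentage points short of the plateau, which gives a time constant near 4.92 min. That is much shorter than the 40 min of standing, so I commit to 29.8 % for now, and summer adds nothing.

Next I reckon the corrections. Autumn removes 26.8 % of the charge as target. The eta flask keeps 73.2 % of the charge, and I take it to refill to the plateau share of that. The gain is the removed part times the share that is not target, 19 points, which brings the total to 48.8 %. Midnight adds 50.0 % of the charge and gains the plateau share of it, 15 points, which is less than autumn gains. I take dawn to leave the share as it is, so I give it no gain.

The weak link is reading the plateau as a balance. The alpha run reaches the same share from 1.55 times the substrate, so a cap on the amount of target does not fit. Both runs carry 0.55 mM of catalyst, however, so a dying catalyst stays open. I commit to the balance all the same.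

The forecast says 30 % now, autumn as best, 49 % after autumn and 30 % after summer, and on the open point it says “I favour equilibrium as the simpler reading”.

The eta flask gives 29.7 % at 40 min, 48.5 % after autumn and 29.7 % after summer, and autumn is best, adding 19 points.

    substrate ⇌ target (K = 15.3, k = 8.15 × 10⁻⁴ /s)
    target + catalyst ⇌ isomer of the product + catalyst, rate k2*[catalyst]*[target] forward; the back reaction follows from the equilibrium constant (K = 2.30, k = 5.15 /M/s)
    isomer of the product + catalyst ⇌ substrate + catalyst, rate k3*[catalyst]*[isomer of the product] forward; the back reaction follows from the equilibrium constant (k = 2.75 /M/s)

At 40.0 min the eta flask holds 1.94 % substrate, 29.7 % target and 68.3 % isomer of the product. A neighbour flask with 0.0022 M of catalyst, 4.00 times the catalyst of the eta flask, has the same substrate charge, so the plateau share puts it at 29.8 %. It gives 29.7 %.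

The numbers in the tables were generated by integration with constants of no real substance; the scatter is artificial.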